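## The problem

The target 27 is an E-chalcone whose ketone-bearing arene (ring A) is fused to a 3-hydroxy-2,2-dimethylchroman: the bridge O1–C2(Me)2–C3(OH)–C4H2 joins C8a to C4a, C5 carries the methoxy group, C8 the enone carbonyl, and only C6 and C7 bear hydrogen. Ring A is therefore a contiguously tetrasubstituted benzene with the carbon chain (C4) between two oxygens and the acyl group ortho to the ring oxygen. Electrophilic substitution on a resorcinol ether does not deliver this pattern reliably, because C6 and C8 are both activated. The single stereocentre, C3 (S), is a secondary carbinol between the benzylic methylene and the quaternary C2. No second stereocentre can relay to it, so it must come from the chiral pool or from a reagent, and its C–O bond must then never be broken. The enone is the fragile part (conjugate addition, reduction, light), and the tertiary aryl ether C2–O1 and the C3 alcohol tolerate acid only within limits, so the chalcone is best made last. The feature that opens a de novo entry is the substitution sequence of ring A itself: C8a(O)–C4a(C)–C5(O)–C6(H)–C7(H)–C8(C) is a 2-alkyl-3-alkoxyphenol with a carbon substituent at the other ortho position. This is what results when a vinylketene (supplying C8a with its oxygen, C6, C7 and C8) is united with a 1-alkoxyalkyne (supplying C4a and C5). If the alkyne already carries C4, C3 and C2 as a protected (S)-diol, one operation installs ring A, the methoxy group, the acetyl precursor and the stereocentre.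

## Retrosynthesis

**27 to 25 and 26.** The Cα=Cβ bond of the enone is cut, giving methyl ketone 25 and 4-hydroxybenzaldehyde 26. Cutting C8–C(=O) instead would require a C8 halide and carbonylation chemistry on a hindered, electron-rich arene. The aldol cut uses a commodity aldehyde and sets the E geometry thermodynamically. Precursor 25 no longer contains the enone. The forward Claisen–Schmidt condensation must tolerate the free C3 hydroxyl and the phenoxide form of 26.

**25 to 23 (through 24).** The O1–C2 bond is cut. Closing the ring at C2 through a tertiary cation leaves the C3–O bond intact. Closure at C3 would instead give a dihydrobenzofuran with inversion, and an O1–C8a cut has no workable forward reaction. Precursor 23 is an open-chain hydroxyacetophenone whose diol is still an acetonide. The forward step must ionise the tertiary carbinol of diol 24 and let the phenol capture the cation faster than a hydride migrates from C3.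

**23 to 21 (through 22).** This is a change of oxidation level only: the acetyl group is traced to a 1-silyloxyethyl group. A free acetyl group on the ketene partner would make an ene-dione diazo ketone. As a silyl ether the group is inert to ketenes and light. It must be oxidised before the acid step, because a benzylic carbinol flanked by an ortho hydroxyl and a para methoxy group would ionise.

**21 to 7 and 16.** Three bonds of ring A are cut at once: C8a–C4a, C5–C6 and C8a–C8. This is the only cut that turns the crowded arene into two acyclic pieces, and its regiochemistry follows from connectivity instead of directing effects. Diazo ketone 7 and ynol ether 16 each have one stereocentre and no ring A. The forward benzannulation must generate a vinylketene from 7, add 16 with the methoxy carbon next to the ketene α-carbon, and close ring A by electrocyclisation with no free hydroxyl present.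

**7 to 1 and 4.** The diazo group is traced to methyl ketone 5 by diazo transfer. Acylating diazomethane with an enoyl chloride would risk pyrazoline formation at the alkene. Enone 5 is cut at its C=C bond into aldehyde 3 and acyl ylide 4. Aldehyde 3 comes from ethyl (S)-lactate 1 through silyl ether 2.

**16 to 8 and 12.** The bond between the propargylic CH2 and the alkyne is cut, giving primary triflate 11 and methoxyacetylene 14, which is made from chloroacetal 12. An acetylide displacement uses the methoxy group of the target as the activating group of the alkyne. Triflate 11 comes from alcohol 10. Alcohol 10 is the thermodynamic acetonide isomer of carbinol 9, the Grignard product of glycerate ester 8, whose stereocentre becomes C3.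

## Roads not taken

**Alternative 1:** The C8–C(=O) and C(=O)–Cα bonds are cut together, giving aryl bromide A2, carbon monoxide and styrene A3.
- Forward step: Pd(OAc)2 with Ph2P(CH2)3PPh2 and Et3N under CO. Oxidative addition of zerovalent palladium into C8–Br, CO insertion, insertion of A3 and β-hydride elimination would give E-enone A1. Methanolysis of both acetates then gives 27.
- Merits: the chalcone is assembled in one catalytic operation, without an acetyl group and without an aldol step on a phenoxide aldehyde. In this segment it is shorter than the chosen plan, which spends steps 11, 12 and 14 on it.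
- Weak points: the bromide is electron-rich and ortho-alkoxylated, so oxidative addition is slow and direct Heck coupling to the stilbene competes with CO insertion. A3 polymerises readily. The alternative also leaves the hard part open: A2 needs its own enantioselective synthesis and a regiocontrolled bromination, or a route through A9.
- Comparison: the chosen plan sets against it a condensation of very low risk and an arene whose C8 substituent is placed by construction.

**Alternative 2:** The C3–O bond is traced to an oxygen atom delivered to the C3=C4 alkene of chromene A5. A5 is available from commercial acetophenone A4 by O-propargylation and Claisen rearrangement, with the acetyl group blocking the other ortho position.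
- Forward step: the chiral (salen)MnCl complex with NaOCl gives epoxide A6. Regioselective reductive opening of the benzylic C4–O bond would give 25.
- Merits: 2,2-dimethylchromenes are the best substrate class for this epoxidation. The route to 27 is about five operations against fourteen, so on step count this road is clearly better.
- Weak points: C4 of A6 is benzylic to a ring with oxygen at both ortho positions of C4a, so the epoxide is prone to solvolysis and rearrangement to the chromanone. The reductive opening must spare the aryl ketone. The configuration is an enantiomeric excess to be measured and possibly upgraded.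
- Comparison: the chosen plan takes C3 from the chiral pool, has no C4-oxygenated intermediate, and builds ring A in a way that lets each substituent be varied independently of the commercial arene.

**Alternative 3:** The C4–C4a bond is cut, giving aryl propargyl ether A7.
- Forward step: Ph3PAuNTf2 with a hindered pyridine N-oxide oxidises the terminal alkyne to an α-oxo gold carbene, which C4a captures to give chromanone A8. Enantioselective ketone reduction (for example Corey–Bakshi–Shibata) would give A9, and the C8 bromide would then be converted into the enone.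
- Merits: the chromanone is reached in two or three steps from a commercial bromophenol. The bromine blocks the other ortho position, so the cyclisation site is unambiguous.
- Weak points: the carbene must attack the hindered position between two oxygens. A8 enolises towards the benzylic carbon and is sensitive to air. The reduction must distinguish a methylene from a quaternary carbon by reagent control. The acyl group must still be introduced late from a hindered bromide next to a free or protected hydroxyl, with the difficulties of alternative 1.
- Comparison: this road is somewhat shorter. The chosen plan offers a stereocentre that is never at risk and no late organometallic step.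

Key step: step 10

Assumption: the configuration of the lactate-derived carbinol in 2 to 22 has no bearing on 27, because this carbon becomes the acetyl carbonyl in step 12; the S series is used only so that every intermediate is a single stereoisomer.

## Steps

Step 1
Reactants: 1 ethyl (S)-lactate
Product: 2 ethyl (S)-2-(tert-butyldimethylsilyloxy)propanoate
Conditions: TBSCl, imidazole, DMF, 0 °C to rt
Reagents that add atoms: tert-butyldimethylsilyl chloride, CC(C)(C)[Si](C)(C)Cl
Why: Standard silyl ether formation on a secondary α-hydroxy ester; it masks the hydroxyl that would otherwise quench the ketene of step 10, and the stereocentre is not touched.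

Step 2
Reactants: 2 ethyl (S)-2-(tert-butyldimethylsilyloxy)propanoate
Product: 3 (S)-2-(tert-butyldimethylsilyloxy)propanal
Conditions: i-Bu2AlH, CH2Cl2, −78 °C; aq potassium sodium tartrate
Reagents that add atoms: none
Why: Partial reduction of an ester to the aldehyde; the tetrahedral adduct is stable at −78 °C and collapses only on work-up, a routine operation for O-silyl lactates.

Step 3
Reactants: 3 (S)-2-(tert-butyldimethylsilyloxy)propanal; 4 1-(triphenyl-λ5-phosphanylidene)propan-2-one
Product: 5 (S,E)-5-(tert-butyldimethylsilyloxy)hex-3-en-2-one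
Conditions: CH2Cl2, rt
Reagents that add atoms: none
Why: Wittig olefination with a stabilised acyl ylide, which is E-selective and delivers the methyl ketone needed for diazo transfer.

Step 4
Reactants: 5 (S,E)-5-(tert-butyldimethylsilyloxy)hex-3-en-2-one
Product: 7 (S,E)-5-(tert-butyldimethylsilyloxy)-1-diazohex-3-en-2-one, via trifluoroacetyl diketone 6 (not isolated)
Conditions: LiN(SiMe3)2, THF, −78 °C; CF3CO2CH2CF3; dilute HCl work-up; then MsN3, Et3N, H2O, MeCN, rt
Reagents that add atoms: 2,2,2-trifluoroethyl trifluoroacetate, O=C(OCC(F)(F)F)C(F)(F)F (atoms kept only in 6); methanesulfonyl azide, CS(=O)(=O)N=[N+]=[N-]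
Why: Detrifluoroacetylative diazo transfer: kinetic deprotonation at the methyl group and Claisen acylation give 6, whose activated methylene accepts the diazo group from MsN3 while the trifluoroacetyl group leaves as the sulfonamide. This is the standard entry to α,β-unsaturated diazo methyl ketones, for which acylation of diazomethane fails through cycloaddition to the alkene.

Step 5
Reactants: 8 methyl (S)-2,2-dimethyl-1,3-dioxolane-4-carboxylate
Product: 9 (S)-2-(2,2-dimethyl-1,3-dioxolan-4-yl)propan-2-ol
Conditions: MeMgBr (excess), Et2O, 0 °C to rt; aq NH4Cl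
Reagents that add atoms: methylmagnesium bromide, C[Mg]Br
Why: Double Grignard addition to an ester creates the gem-dimethyl carbinol that becomes C2; the α-alkoxy stereocentre (future C3) is not involved.

Step 6
Reactants: 9 (S)-2-(2,2-dimethyl-1,3-dioxolan-4-yl)propan-2-ol
Product: 10 [(4S)-2,2,5,5-tetramethyl-1,3-dioxolan-4-yl]methanol
Conditions: camphorsulfonic acid (cat.), acetone, rt; Et3N quench
Reagents that add atoms: none
Why: Acid-catalysed acetal migration under thermodynamic control: the more highly substituted dioxolane spanning the secondary and tertiary oxygens is expected to be favoured and frees the primary hydroxyl. Only acetal C–O bonds are exchanged, so the configuration is kept.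

Step 7
Reactants: 10 [(4S)-2,2,5,5-tetramethyl-1,3-dioxolan-4-yl]methanol
Product: 11 [(4S)-2,2,5,5-tetramethyl-1,3-dioxolan-4-yl]methyl trifluoromethanesulfonate
Conditions: Tf2O, pyridine, CH2Cl2, −20 °C
Reagents that add atoms: trifluoromethanesulfonic anhydride, O=S(=O)(OS(=O)(=O)C(F)(F)F)C(F)(F)F
Why: Sulfonylation of a primary alcohol; the triflate is chosen because a β-branched, β-oxygenated carbon is a poor SN2 site for halides or tosylates, and it is used at once.

Step 8
Reactants: 12 chloroacetaldehyde dimethyl acetal
Product: 14 methoxyacetylene, via sodium methoxyacetylide 13 (not isolated)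
Conditions: NaNH2 (3 equiv), liquid NH3, −33 °C; cold aq NH4Cl; distil into THF at −78 °C
Reagents that add atoms: sodium amide, [Na+].[NH2-] (sodium kept only in 13)
Why: Two base-induced eliminations (methanol, then HCl) and deprotonation give the acetylide 13, the classical preparation of 1-alkoxyalkynes from α-chloro acetals; protonation releases the volatile alkyne, which is kept as a cold THF solution.

Step 9
Reactants: 14 methoxyacetylene; 11 [(4S)-2,2,5,5-tetramethyl-1,3-dioxolan-4-yl]methyl trifluoromethanesulfonate
Product: 16 (4S)-4-(3-methoxyprop-2-yn-1-yl)-2,2,5,5-tetramethyl-1,3-dioxolane, via lithium methoxyacetylide 15 (not isolated)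
Conditions: n-BuLi, THF, −78 °C; then 11, DMPU, −78 to −10 °C
Reagents that add atoms: n-butyllithium, [Li]CCCC (lithium kept only in 15)
Why: SN2 alkylation of a lithium acetylide by a primary triflate in THF/DMPU, a well-established reaction for dioxolanylmethyl triflates; amine-free generation of 15 avoids N-alkylation, and the stereocentre is adjacent to but not part of the reacting carbon.

Step 10
Reactants: 7 (S,E)-5-(tert-butyldimethylsilyloxy)-1-diazohex-3-en-2-one; 16 (4S)-4-(3-methoxyprop-2-yn-1-yl)-2,2,5,5-tetramethyl-1,3-dioxolane
Product: 21 6-[(1S)-1-(tert-butyldimethylsilyloxy)ethyl]-3-methoxy-2-{[(4S)-2,2,5,5-tetramethyl-1,3-dioxolan-4-yl]methyl}phenol, via vinylketene 17 (not isolated), via vinylcyclobutenone 18 (not isolated), via dienylketene 19 (not isolated), via cyclohexadienone 20 (not isolated)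
Conditions: 16 (1.3 equiv), ClCH2CH2Cl, hν (254 nm, low-pressure Hg lamps, Vycor), rt; then 80 °C
Reagents that add atoms: none
Why: This is the Danheiser benzannulation in its diazo ketone form, a known reaction of α,β-unsaturated diazo ketones with alkoxyalkynes. Irradiation expels N2 from 7 and photochemical Wolff rearrangement (1,2-shift of the alkenyl group) gives vinylketene 17. Ynol ether 16, whose carbon remote from oxygen is the nucleophilic one, adds across the ketene C=C bond in a [2+2] cycloaddition that joins that carbon to the ketene carbonyl carbon (C4a–C8a) and the methoxy-bearing carbon to the ketene α-carbon (C5–C6), giving cyclobutenone 18. Reversible 4π electrocyclic opening of 18, driven by light and then by heat, gives dienylketene 19; the geometry that cannot cyclise reverts to 18, so material funnels through the isomer shown. Ring A is closed by thermally allowed disrotatory 6π electrocyclisation of 19 (bond C8a–C8) to dienone 20, which tautomerises to phenol 21. No lasting stereocentre is created: the sp3 centres of 18 and 20 vanish on aromatisation, and the two existing centres are remote from every bond made or broken. The step needs regioselectivity in the [2+2] event, secured by the polarisation of the ynol ether, and chemoselective capture of the ketene by the alkyne, secured by masking every hydroxyl as silyl ether or acetal and by the slight excess of 16.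

Step 11
Reactants: 21 6-[(1S)-1-(tert-butyldimethylsilyloxy)ethyl]-3-methoxy-2-{[(4S)-2,2,5,5-tetramethyl-1,3-dioxolan-4-yl]methyl}phenol
Product: 22 6-[(1S)-1-hydroxyethyl]-3-methoxy-2-{[(4S)-2,2,5,5-tetramethyl-1,3-dioxolan-4-yl]methyl}phenol
Conditions: Bu4NF, THF, 0 °C to rt; aq NH4Cl
Reagents that add atoms: none
Why: Fluoride cleavage of a secondary silyl ether; the acetonide is inert, and the neutral work-up avoids ionisation of the electron-rich benzylic carbinol.

Step 12
Reactants: 22 6-[(1S)-1-hydroxyethyl]-3-methoxy-2-{[(4S)-2,2,5,5-tetramethyl-1,3-dioxolan-4-yl]methyl}phenol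
Product: 23 1-(2-hydroxy-4-methoxy-3-{[(4S)-2,2,5,5-tetramethyl-1,3-dioxolan-4-yl]methyl}phenyl)ethan-1-one
Conditions: MnO2, CH2Cl2, rt
Reagents that add atoms: none
Why: Selective oxidation of a benzylic alcohol to the aryl ketone, known for ortho-hydroxybenzyl alcohols; it removes the acid-labile benzylic carbinol before step 13 and gives a hydrogen-bonded 2-hydroxyacetophenone.

Step 13
Reactants: 23 1-(2-hydroxy-4-methoxy-3-{[(4S)-2,2,5,5-tetramethyl-1,3-dioxolan-4-yl]methyl}phenyl)ethan-1-one
Product: 25 1-[(3S)-3-hydroxy-5-methoxy-2,2-dimethyl-3,4-dihydro-2H-chromen-8-yl]ethan-1-one, via diol 24 (not isolated)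
Conditions: aq HCl, MeOH, 50 °C; then TsOH·H2O, toluene, 90 °C
Reagents that add atoms: none
Why: Aqueous acid hydrolyses the acetonide to diol 24; under dehydrating acid the tertiary carbinol ionises and the phenol oxygen captures the cation at C2 through a six-membered transition state (SN1 cyclodehydration, as in acid closures of chromans from phenols with tertiary carbinol side chains). The C3–O bond is never broken, so the S configuration is retained.

Step 14
Reactants: 25 1-[(3S)-3-hydroxy-5-methoxy-2,2-dimethyl-3,4-dihydro-2H-chromen-8-yl]ethan-1-one; 26 4-hydroxybenzaldehyde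
Product: 27 (2E)-1-[(3S)-3-hydroxy-5-methoxy-2,2-dimethyl-3,4-dihydro-2H-chromen-8-yl]-3-(4-hydroxyphenyl)prop-2-en-1-one
Conditions: KOH, EtOH/H2O, rt to 50 °C; then dilute HCl to pH 5
Reagents that add atoms: none
Why: Claisen–Schmidt condensation: enolate addition to the aldehyde and E1cB loss of water give the thermodynamically favoured E enone. The ketone has no free ortho hydroxyl, so flavanone formation is excluded, and the C3 carbinol is inert to aqueous base.

## Compound list

1 | ethyl (S)-lactate | CCOC(=O)[C@H](C)O | starting material
2 | ethyl (S)-2-(tert-butyldimethylsilyloxy)propanoate | CCOC(=O)[C@H](C)O[Si](C)(C)C(C)(C)C | intermediate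
3 | (S)-2-(tert-butyldimethylsilyloxy)propanal | O=C[C@H](C)O[Si](C)(C)C(C)(C)C | intermediate
4 | 1-(triphenyl-λ5-phosphanylidene)propan-2-one | CC(=O)C=P(c1ccccc1)(c1ccccc1)c1ccccc1 | starting material
5 | (S,E)-5-(tert-butyldimethylsilyloxy)hex-3-en-2-one | CC(=O)/C=C/[C@H](C)O[Si](C)(C)C(C)(C)C | intermediate
6 | (S,E)-7-(tert-butyldimethylsilyloxy)-1,1,1-trifluorooct-5-ene-2,4-dione | O=C(CC(=O)/C=C/[C@H](C)O[Si](C)(C)C(C)(C)C)C(F)(F)F | intermediate
7 | (S,E)-5-(tert-butyldimethylsilyloxy)-1-diazohex-3-en-2-one | C[C@H](O[Si](C)(C)C(C)(C)C)/C=C/C(=O)C=[N+]=[N-] | intermediate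
8 | methyl (S)-2,2-dimethyl-1,3-dioxolane-4-carboxylate | COC(=O)[C@@H]1COC(C)(C)O1 | starting material
9 | (S)-2-(2,2-dimethyl-1,3-dioxolan-4-yl)propan-2-ol | CC(C)(O)[C@@H]1COC(C)(C)O1 | intermediate
10 | [(4S)-2,2,5,5-tetramethyl-1,3-dioxolan-4-yl]methanol | OC[C@@H]1OC(C)(C)OC1(C)C | intermediate
11 | [(4S)-2,2,5,5-tetramethyl-1,3-dioxolan-4-yl]methyl trifluoromethanesulfonate | O=S(=O)(OC[C@@H]1OC(C)(C)OC1(C)C)C(F)(F)F | intermediate
12 | chloroacetaldehyde dimethyl acetal | COC(CCl)OC | starting material
13 | sodium methoxyacetylide | COC#C[Na] | intermediate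
14 | methoxyacetylene | COC#C | intermediate
15 | lithium methoxyacetylide | COC#C[Li] | intermediate
16 | (4S)-4-(3-methoxyprop-2-yn-1-yl)-2,2,5,5-tetramethyl-1,3-dioxolane | COC#CC[C@@H]1OC(C)(C)OC1(C)C | intermediate
17 | (3E,5S)-5-(tert-butyldimethylsilyloxy)hexa-1,3-dien-1-one | O=C=C/C=C/[C@H](C)O[Si](C)(C)C(C)(C)C | intermediate
18 | 4-[(1E,3S)-3-(tert-butyldimethylsilyloxy)but-1-en-1-yl]-3-methoxy-2-{[(4S)-2,2,5,5-tetramethyl-1,3-dioxolan-4-yl]methyl}cyclobut-2-en-1-one (both configurations at C4) | COC1=C(C[C@@H]2OC(C)(C)OC2(C)C)C(=O)C1/C=C/[C@H](C)O[Si](C)(C)C(C)(C)C | intermediate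
19 | (3E,5E,7S)-7-(tert-butyldimethylsilyloxy)-3-methoxy-2-{[(4S)-2,2,5,5-tetramethyl-1,3-dioxolan-4-yl]methyl}octa-1,3,5-trien-1-one | O=C=C(C[C@@H]1OC(C)(C)OC1(C)C)/C(OC)=C\C=C\[C@H](C)O[Si](C)(C)C(C)(C)C | intermediate
20 | 6-[(1S)-1-(tert-butyldimethylsilyloxy)ethyl]-3-methoxy-2-{[(4S)-2,2,5,5-tetramethyl-1,3-dioxolan-4-yl]methyl}cyclohexa-2,4-dien-1-one (both configurations at C6) | COC1=C(C[C@@H]2OC(C)(C)OC2(C)C)C(=O)C(C=C1)[C@H](C)O[Si](C)(C)C(C)(C)C | intermediate
21 | 6-[(1S)-1-(tert-butyldimethylsilyloxy)ethyl]-3-methoxy-2-{[(4S)-2,2,5,5-tetramethyl-1,3-dioxolan-4-yl]methyl}phenol | COc1ccc([C@H](C)O[Si](C)(C)C(C)(C)C)c(O)c1C[C@@H]2OC(C)(C)OC2(C)C | intermediate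
22 | 6-[(1S)-1-hydroxyethyl]-3-methoxy-2-{[(4S)-2,2,5,5-tetramethyl-1,3-dioxolan-4-yl]methyl}phenol | COc1ccc([C@H](C)O)c(O)c1C[C@@H]2OC(C)(C)OC2(C)C | intermediate
23 | 1-(2-hydroxy-4-methoxy-3-{[(4S)-2,2,5,5-tetramethyl-1,3-dioxolan-4-yl]methyl}phenyl)ethan-1-one | COc1ccc(C(C)=O)c(O)c1C[C@@H]2OC(C)(C)OC2(C)C | intermediate
24 | 1-{3-[(2S)-2,3-dihydroxy-3-methylbutyl]-2-hydroxy-4-methoxyphenyl}ethan-1-one | COc1ccc(C(C)=O)c(O)c1C[C@H](O)C(C)(C)O | intermediate
25 | 1-[(3S)-3-hydroxy-5-methoxy-2,2-dimethyl-3,4-dihydro-2H-chromen-8-yl]ethan-1-one | COc1ccc(C(C)=O)c2c1C[C@H](O)C(C)(C)O2 | intermediate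
26 | 4-hydroxybenzaldehyde | O=Cc1ccc(O)cc1 | starting material
27 | (2E)-1-[(3S)-3-hydroxy-5-methoxy-2,2-dimethyl-3,4-dihydro-2H-chromen-8-yl]-3-(4-hydroxyphenyl)prop-2-en-1-one | COc1ccc(C(=O)/C=C/c2ccc(O)cc2)c2c1C[C@H](O)C(C)(C)O2 | target

## Step count and least certain steps

Total: 14 steps. Longest linear sequence: 9 steps (8, 9, 10, 11, 16, 21, 22, 23, 25, 27; the branch from 1 is equally long).

**Step 10 (key step).** The most likely failures are capture of the vinylketene by the product phenol or by a second ketene when cycloaddition is slow, photochemical E/Z isomerisation or secondary photolysis of the diazo enone, and acid-induced hydration of the ynol ether if the chlorinated solvent photodegrades. The fallback generates the ketene thermally and stages the cascade. It sets out from 3 and 16 and comes back at 21. Wittig reaction of 3 with the ylide from (2-carboxyethyl)triphenylphosphonium bromide and NaN(SiMe3)2 gives (3Z,5S)-5-(tert-butyldimethylsilyloxy)hex-3-enoic acid F1. 1-Chloro-N,N,2-trimethylprop-1-en-1-amine converts it under neutral conditions into (3Z,5S)-5-(tert-butyldimethylsilyloxy)hex-3-enoyl chloride F2. Slow addition of F2 to Et3N and 16 in CH2Cl2 produces (3Z,5S)-5-(tert-butyldimethylsilyloxy)hexa-1,3-dien-1-one F3 by dehydrochlorination. F3 is trapped in the dark as 4-[(1Z,3S)-3-(tert-butyldimethylsilyloxy)but-1-en-1-yl]-3-methoxy-2-{[(4S)-2,2,5,5-tetramethyl-1,3-dioxolan-4-yl]methyl}cyclobut-2-en-1-one F4. Isolated F4 is heated in toluene, where ring opening and 6π closure lead through 20 to 21.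

**Step 13.** After ionisation at C2, hydride migration from C3 (pinacol-type rearrangement to an isopropyl ketone) or proton loss may outrun capture by a phenol whose nucleophilicity is lowered by its hydrogen bond to the acetyl group. The fallback replaces the free cation by an acyloxonium-type ionisation. It sets out from 24 (step 13 stopped after the hydrolysis stage) and comes back at 25. MeC(OMe)3 with catalytic pyridinium p-toluenesulfonate gives 1-(2-hydroxy-4-methoxy-3-{[(4S)-2-methoxy-2,5,5-trimethyl-1,3-dioxolan-4-yl]methyl}phenyl)ethan-1-one F5. BF3·OEt2 in CH2Cl2 removes the methoxide, and the phenol oxygen opens the ring at the tertiary carbon with assistance from the acetate oxygen. No free hydroxyl remains at C3 to drive a hydride shift. The product is (3S)-8-acetyl-5-methoxy-2,2-dimethyl-3,4-dihydro-2H-chromen-3-yl acetate F6, and K2CO3 in MeOH releases 25.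

**Step 6.** The equilibrium may not lie far enough towards 10: incomplete migration, or diversion into the six-membered acetal spanning the primary and tertiary oxygens. The fallback differentiates the hydroxyls kinetically. It sets out from 9 and comes back at 10. Aqueous acetic acid gives (S)-3-methylbutane-1,2,3-triol F7. Pivaloyl chloride and pyridine at 0 °C acylate only the primary hydroxyl, giving (S)-2,3-dihydroxy-3-methylbutyl pivalate F8. 2-Methoxypropene with catalytic pyridinium p-toluenesulfonate gives [(4S)-2,2,5,5-tetramethyl-1,3-dioxolan-4-yl]methyl pivalate F9. NaOMe in MeOH removes the ester to give 10.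

**Step 9.** Substitution at a primary carbon that is β-branched and β-oxygenated may be slow enough for elimination or decay of the triflate and of the thermally fragile acetylide to compete. The fallback makes the same C–C bond by epoxide opening at an unhindered CH2. It sets out from 14 and comes back at 24.
- Acetylide 15 with BF3·OEt2 at −78 °C opens commercial methyl (S)-oxirane-2-carboxylate at C3 to give methyl (S)-2-hydroxy-5-methoxypent-4-ynoate F10.
- Excess MeMgBr gives (S)-6-methoxy-2-methylhex-5-yne-2,3-diol F11.
- Et3SiOSO2CF3 with 2,6-lutidine gives (3S)-6-methoxy-2-methyl-2,3-bis(triethylsilyloxy)hex-5-yne F12.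
- Benzannulation with 7 under the conditions of step 10 gives 6-[(1S)-1-(tert-butyldimethylsilyloxy)ethyl]-3-methoxy-2-[(2S)-3-methyl-2,3-bis(triethylsilyloxy)butyl]phenol F13.
- Bu4NF removes all three silyl groups to give (2S)-1-{2-hydroxy-3-[(1S)-1-hydroxyethyl]-6-methoxyphenyl}-3-methylbutane-2,3-diol F14.
- MnO2 oxidises the benzylic carbinol to 24, which enters the second stage of step 13.

**Step 14.** Addition of the enolate may stall once 26 is deprotonated to its unreactive phenoxide, leaving time for side reactions of the aldehyde. The fallback removes the phenoxide by protection. It sets out from 25 and comes back at 27. Condensation of 25 with commercial 4-(methoxymethoxy)benzaldehyde (KOH, EtOH) gives (2E)-1-[(3S)-3-hydroxy-5-methoxy-2,2-dimethyl-3,4-dihydro-2H-chromen-8-yl]-3-[4-(methoxymethoxy)phenyl]prop-2-en-1-one F15. HCl in MeOH at 50 °C cleaves the acetal to give 27.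

## Further compounds

F1 | step 10 | (3Z,5S)-5-(tert-butyldimethylsilyloxy)hex-3-enoic acid | C[C@H](O[Si](C)(C)C(C)(C)C)/C=C\CC(=O)O
F2 | step 10 | (3Z,5S)-5-(tert-butyldimethylsilyloxy)hex-3-enoyl chloride | C[C@H](O[Si](C)(C)C(C)(C)C)/C=C\CC(=O)Cl
F3 | step 10 | (3Z,5S)-5-(tert-butyldimethylsilyloxy)hexa-1,3-dien-1-one | O=C=C/C=C\[C@H](C)O[Si](C)(C)C(C)(C)C
F4 | step 10 | 4-[(1Z,3S)-3-(tert-butyldimethylsilyloxy)but-1-en-1-yl]-3-methoxy-2-{[(4S)-2,2,5,5-tetramethyl-1,3-dioxolan-4-yl]methyl}cyclobut-2-en-1-one (both configurations at C4) | COC1=C(C[C@@H]2OC(C)(C)OC2(C)C)C(=O)C1/C=C\[C@H](C)O[Si](C)(C)C(C)(C)C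
F5 | step 13 | 1-(2-hydroxy-4-methoxy-3-{[(4S)-2-methoxy-2,5,5-trimethyl-1,3-dioxolan-4-yl]methyl}phenyl)ethan-1-one (both configurations at the orthoester carbon) | COc1ccc(C(C)=O)c(O)c1C[C@@H]1OC(C)(OC)OC1(C)C
F6 | step 13 | (3S)-8-acetyl-5-methoxy-2,2-dimethyl-3,4-dihydro-2H-chromen-3-yl acetate | COc1ccc(C(C)=O)c2c1C[C@H](OC(C)=O)C(C)(C)O2
F7 | step 6 | (S)-3-methylbutane-1,2,3-triol | CC(C)(O)[C@@H](O)CO
F8 | step 6 | (S)-2,3-dihydroxy-3-methylbutyl pivalate | CC(C)(O)[C@@H](O)COC(=O)C(C)(C)C
F9 | step 6 | [(4S)-2,2,5,5-tetramethyl-1,3-dioxolan-4-yl]methyl pivalate | CC(C)(C)C(=O)OC[C@@H]1OC(C)(C)OC1(C)C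
F10 | step 9 | methyl (S)-2-hydroxy-5-methoxypent-4-ynoate | COC#CC[C@H](O)C(=O)OC
F11 | step 9 | (S)-6-methoxy-2-methylhex-5-yne-2,3-diol | COC#CC[C@H](O)C(C)(C)O
F12 | step 9 | (3S)-6-methoxy-2-methyl-2,3-bis(triethylsilyloxy)hex-5-yne | COC#CC[C@H](O[Si](CC)(CC)CC)C(C)(C)O[Si](CC)(CC)CC
F13 | step 9 | 6-[(1S)-1-(tert-butyldimethylsilyloxy)ethyl]-3-methoxy-2-[(2S)-3-methyl-2,3-bis(triethylsilyloxy)butyl]phenol | COc1ccc([C@H](C)O[Si](C)(C)C(C)(C)C)c(O)c1C[C@H](O[Si](CC)(CC)CC)C(C)(C)O[Si](CC)(CC)CC
F14 | step 9 | (2S)-1-{2-hydroxy-3-[(1S)-1-hydroxyethyl]-6-methoxyphenyl}-3-methylbutane-2,3-diol | COc1ccc([C@H](C)O)c(O)c1C[C@H](O)C(C)(C)O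
F15 | step 14 | (2E)-1-[(3S)-3-hydroxy-5-methoxy-2,2-dimethyl-3,4-dihydro-2H-chromen-8-yl]-3-[4-(methoxymethoxy)phenyl]prop-2-en-1-one | COc1ccc(C(=O)/C=C/c2ccc(OCOC)cc2)c2c1C[C@H](O)C(C)(C)O2
A1 | alternative 1 | (3S)-8-{(2E)-3-[4-(acetyloxy)phenyl]prop-2-enoyl}-5-methoxy-2,2-dimethyl-3,4-dihydro-2H-chromen-3-yl acetate | COc1ccc(C(=O)/C=C/c2ccc(OC(C)=O)cc2)c2c1C[C@H](OC(C)=O)C(C)(C)O2
A2 | alternative 1 | (3S)-8-bromo-5-methoxy-2,2-dimethyl-3,4-dihydro-2H-chromen-3-yl acetate | COc1ccc(Br)c2c1C[C@H](OC(C)=O)C(C)(C)O2
A3 | alternative 1 | 4-ethenylphenyl acetate | CC(=O)Oc1ccc(C=C)cc1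
A4 | alternative 2 | 1-(2-hydroxy-4-methoxyphenyl)ethan-1-one | COc1ccc(C(C)=O)c(O)c1
A5 | alternative 2 | 1-(5-methoxy-2,2-dimethyl-2H-chromen-8-yl)ethan-1-one | COc1ccc(C(C)=O)c2c1C=CC(C)(C)O2
A6 | alternative 2 | (3S,4S)-8-acetyl-3,4-epoxy-5-methoxy-2,2-dimethylchroman | COc1ccc(C(C)=O)c2c1[C@@H]3O[C@@H]3C(C)(C)O2
A7 | alternative 3 | 1-bromo-4-methoxy-2-[(2-methylbut-3-yn-2-yl)oxy]benzene | COc1ccc(Br)c(OC(C)(C)C#C)c1
A8 | alternative 3 | 8-bromo-5-methoxy-2,2-dimethylchroman-3-one | COc1ccc(Br)c2c1CC(=O)C(C)(C)O2
A9 | alternative 3 | (3S)-8-bromo-5-methoxy-2,2-dimethyl-3,4-dihydro-2H-chromen-3-ol | COc1ccc(Br)c2c1C[C@H](O)C(C)(C)O2
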